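**Retrosynthetic overview**
1. The plan rests on the 1,3,5-pattern of the single six-membered ring. The chain-bearing C3 alternates with the oxygenated C1 (carbonyl) and C5 (OMe), which is the imprint of a C18-acyl-primed tetraketide (a 5-alkylresorcinol). Only the oxygens on C2 and C4 fall outside this pattern.
2. The C2 oxygen is removed first (Thiele–Winter acetoxylation, deacetylation, autoxidation). The C4 oxygen follows (para-oxidation of 3-heptadecyl-5-methoxyphenol).
3. The phenol is traced to methyl 2-heptadecyl-4,6-dihydroxybenzoate. The ester first steers O-methylation to the remote OH and then leaves as CO2.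
4. The only ring is opened between the ester-bearing and the chain-bearing carbon (the future C2–C3). In the forward direction this is an intramolecular aldol of methyl 3,5,7-trioxotetracosanoate, chain C2 onto the C7 ketone.
5. The open chain is cut at C6–C7 into methyl stearate and the trianion of methyl 3,5-dioxohexanoate, which comes from 4-hydroxy-6-methyl-2-pyranone.

Key step: step 3

Remark: the side chain is read as unbranched heptadecyl, and the target has no stereocentre. Poly-β-carbonyl compounds are drawn as keto forms although they are largely enolised. Chain atoms C3, C2, C7, C6, C5, C4 become ring atoms C1, C2, C3, C4, C5, C6 of the quinone.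

**Step 1**
Reactants: 1 4-hydroxy-6-methyl-2H-pyran-2-one
Product: 2 methyl 3,5-dioxohexanoate
Conditions: Mg(OMe)2 (commercial solution in MeOH), MeOH, reflux; cold 2 M HCl
Reagents that add atoms: magnesium methoxide, [Mg+2].[O-]C.[O-]C (methoxide in exchange with the solvent methanol, CO)
Why: Alkoxide-induced ring opening (methanolysis) of a 4-hydroxy-2-pyranone, in which methoxide adds to the lactone carbonyl and the divalent magnesium ion holds the released β,δ-diketo ester as a chelated enolate, so that re-closure is suppressed until the cold acid quench.

**Step 2**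
Reactants: 2 methyl 3,5-dioxohexanoate; 3 methyl stearate (methyl octadecanoate)
Product: 5 methyl 3,5,7-trioxotetracosanoate, via trilithium trienolate 4 (not isolated)
Conditions: 2 (2 equiv), LiN(i-Pr)2 (commercial solution, 6.2 equiv), THF, 0 °C; 3 (1 equiv) in THF, 0 °C to rt; cold 1 M HCl; crystallisation, no silica gel
Reagents that add atoms: none
Why: Claisen-type C-acylation of a poly-β-carbonyl trianion, in which the terminal carbanion (formed last and stabilised least) is the most nucleophilic site and attacks the ester carbonyl of 3, while the second equivalent of 4 takes up the acidic proton of the new C6 methylene so that the acylation does not stop half-way.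

**Step 3**
Reactants: 5 methyl 3,5,7-trioxotetracosanoate
Product: 7 methyl 2-heptadecyl-4,6-dihydroxybenzoate, via cyclic aldol adduct 6 (not isolated)
Conditions: aq. Na2B4O7 buffer (pH 9.2), THF–MeOH, rt, N2; then 1 M HCl
Reagents that add atoms: none
Why: At pH about 9 compound 5 exists as a rapidly equilibrating set of enols and monoenolates; in the one deprotonated at C2 (between the ester and the C3 ketone) this carbon adds to the C7 ketone to give the cyclic aldol 6, which loses water by an E1cB path and tautomerises at its two remaining ring ketones to aromatic 7. The closest known reaction type is the biomimetic aldol-type cyclisation of 3,5,7-triketo esters and acids to 6-substituted 2,4-dihydroxybenzoates in weakly basic hydroxylic media. The one ring is closed in the 6-(enolendo)-exo-trig mode by the new C2–C7 bond, which ends as C2–C3 of the quinone. No stereocentre has to be controlled, since the two of 6 vanish on aromatisation. The step needs chemoselectivity for this closure over Claisen closure (C6 onto the ester carbonyl, towards an acylphloroglucinol) and over lactonisation of the C5 enol oxygen onto the ester (towards a 4-hydroxy-2-pyranone). This is secured by a mild buffer free of chelating metal ions and strong alkoxide, so that C7 stays an un-ionised ketone more electrophilic than the ester, by the reversible aldol addition being drained through irreversible aromatisation, and by the THF–MeOH co-solvent that keeps the amphiphilic C17 substrate in solution.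

**Step 4**
Reactants: 7 methyl 2-heptadecyl-4,6-dihydroxybenzoate
Product: 8 methyl 2-heptadecyl-6-hydroxy-4-methoxybenzoate
Conditions: MeI (1.05 equiv), K2CO3, acetone, rt to 40 °C
Reagents that add atoms: iodomethane, CI
Why: Williamson ether synthesis with hydrogen-bond discrimination, in which the 6-OH is locked to the ester carbonyl and is less acidic and shielded, so one equivalent of MeI should alkylate only the 4-OH; this avoids the statistical methylation that the symmetric resorcinol would suffer after loss of the ester, and it fixes the future C5 (OMe) against C1 (free OH).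

**Step 5**
Reactants: 8 methyl 2-heptadecyl-6-hydroxy-4-methoxybenzoate
Product: 10 3-heptadecyl-5-methoxyphenol, via 2-heptadecyl-6-hydroxy-4-methoxybenzoic acid 9 (not isolated)
Conditions: KOH, ethylene glycol–H2O, 130 °C, N2; 2 M HCl; crude acid in DMF, 140 °C until gas evolution ends
Reagents that add atoms: none
Why: Saponification of the hindered salicylate followed by protodecarboxylation, in which the carboxyl-bearing ring carbon lies ortho and para to oxygen donors, so ipso-protonation and loss of CO2 are easy on heating (general for 2-hydroxy-4-alkoxy-6-alkylbenzoic acids) and the aryl methyl ether is inert at this temperature.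

**Step 6**
Reactants: 10 3-heptadecyl-5-methoxyphenol
Product: 11 2-heptadecyl-6-methoxycyclohexa-2,5-diene-1,4-dione
Conditions: ON(SO3K)2 (2.5 equiv), KH2PO4, n-Bu4NHSO4 (cat.), H2O–CH2Cl2, rt
Reagents that add atoms: potassium nitrosodisulfonate ON(SO3K)2, [K+].[K+].[O]N(S(=O)(=O)[O-])S(=O)(=O)[O-]
Why: Teuber oxidation, in which the first equivalent of the radical salt gives the phenoxyl radical, the second couples through oxygen at the free para carbon (high spin density, reinforced by the adjacent OMe), and loss of imidodisulfonate gives the para-quinone, with phase transfer bringing the oxidant to the lipophilic phenol.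

**Step 7**
Reactants: 11 2-heptadecyl-6-methoxycyclohexa-2,5-diene-1,4-dione
Product: 12 3-heptadecyl-5-methoxybenzene-1,2,4-triyl triacetate
Conditions: Ac2O, conc. H2SO4 (cat.), rt
Reagents that add atoms: acetic anhydride, CC(=O)OC(C)=O
Why: Thiele–Winter acetoxylation, in which the C5 methoxy group donates as a vinylogous ester into C1=O and makes C6 electron-rich, so the activated C4 carbonyl directs acetate to its only electrophilic free β-carbon, C2, and enolisation with acetylation of both phenols gives the triacetate.

**Step 8**
Reactants: 12 3-heptadecyl-5-methoxybenzene-1,2,4-triyl triacetate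
Product: 14 irisoquin B (3-heptadecyl-2-hydroxy-5-methoxycyclohexa-2,5-diene-1,4-dione), via 3-heptadecyl-5-methoxybenzene-1,2,4-triol 13 (not isolated)
Conditions: HCl (cat.), MeOH, reflux, N2; evaporate; air, KH2PO4/K2HPO4 buffer (pH 7)–Et2O, rt
Reagents that add atoms: none
Why: Acid-catalysed transesterification frees the hydroxyhydroquinone under nitrogen, and autoxidation of this very electron-rich triol at neutral pH gives the 2-hydroxy-1,4-quinone tautomer; removing the acid before oxidation prevents Fischer-type O-methylation of the C2 hydroxyl, and the absence of hydroxide spares the C5 methoxy group.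

**Compound list**
1 | 4-hydroxy-6-methyl-2H-pyran-2-one | CC1=CC(O)=CC(=O)O1 | starting material
2 | methyl 3,5-dioxohexanoate | CC(=O)CC(=O)CC(=O)OC | intermediate
3 | methyl stearate (methyl octadecanoate) | CCCCCCCCCCCCCCCCCC(=O)OC | starting material
4 | trilithium trienolate of methyl 3,5-dioxohexanoate (not isolated) | [Li+].[Li+].[Li+].C=C([O-])C=C([O-])C=C([O-])OC | intermediate
5 | methyl 3,5,7-trioxotetracosanoate | CCCCCCCCCCCCCCCCCC(=O)CC(=O)CC(=O)CC(=O)OC | intermediate
6 | methyl 2-heptadecyl-2-hydroxy-4,6-dioxocyclohexane-1-carboxylate (diastereomer mixture, not isolated) | CCCCCCCCCCCCCCCCCC1(O)CC(=O)CC(=O)C1C(=O)OC | intermediate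
7 | methyl 2-heptadecyl-4,6-dihydroxybenzoate | CCCCCCCCCCCCCCCCCc1cc(O)cc(O)c1C(=O)OC | intermediate
8 | methyl 2-heptadecyl-6-hydroxy-4-methoxybenzoate | CCCCCCCCCCCCCCCCCc1cc(OC)cc(O)c1C(=O)OC | intermediate
9 | 2-heptadecyl-6-hydroxy-4-methoxybenzoic acid (not isolated) | CCCCCCCCCCCCCCCCCc1cc(OC)cc(O)c1C(=O)O | intermediate
10 | 3-heptadecyl-5-methoxyphenol | CCCCCCCCCCCCCCCCCc1cc(O)cc(OC)c1 | intermediate
11 | 2-heptadecyl-6-methoxycyclohexa-2,5-diene-1,4-dione | CCCCCCCCCCCCCCCCCC1=CC(=O)C=C(OC)C1=O | intermediate
12 | 3-heptadecyl-5-methoxybenzene-1,2,4-triyl triacetate | CCCCCCCCCCCCCCCCCc1c(OC(C)=O)c(OC(C)=O)cc(OC)c1OC(C)=O | intermediate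
13 | 3-heptadecyl-5-methoxybenzene-1,2,4-triol (not isolated) | CCCCCCCCCCCCCCCCCc1c(O)c(O)cc(OC)c1O | intermediate
14 | irisoquin B, 3-heptadecyl-2-hydroxy-5-methoxycyclohexa-2,5-diene-1,4-dione | CCCCCCCCCCCCCCCCCC1=C(O)C(=O)C=C(OC)C1=O | target

**Total step count:** 8. **Longest linear sequence:** 8 steps (1 to 14).

**Steps most likely to fail**

(a) Step 3, the key step. The chain may close through the wrong pair of atoms, with either the C6 carbanion or the C5 enol oxygen attacking the ester carbonyl. The aldol may also stall because the amphiphilic enolate aggregates in the partly aqueous medium.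

The fallback leaves the biomimetic closure for the known Michael–Claisen–dehydrogenation route to 6-alkylresorcylates. It sets out from 3 and returns at 7.
- Compound 3 is reduced with i-Bu2AlH (dilute CH2Cl2, −78 °C) to octadecanal F1.
- Wittig olefination with Ph3P=CHC(O)CH3 in toluene gives (E)-henicos-3-en-2-one F2.
- Dimethyl malonate and NaOMe in refluxing MeOH add in the Michael sense. The methyl ketone then closes onto one ester by Claisen condensation, giving methyl 6-heptadecyl-2-hydroxy-4-oxocyclohex-2-ene-1-carboxylate F3.
- Bromination–dehydrobromination with Br2 in DMF (0 °C, then 80 °C) aromatises the ring to 7.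

(b) Step 2. Proton transfer may outrun C-acylation. The trianion can deprotonate the enolisable ester at its α-carbon, and the more acidic product can quench the trianion, so conversion stays low.

The fallback builds the same chain in masked form and releases it under neutral conditions. It sets out from 3 and returns at 5.
- Compound 3 with MeNHOMe·HCl and i-PrMgCl (THF, −20 °C) gives N-methoxy-N-methyloctadecanamide F4.
- Commercial 2,2,6-trimethyl-4H-1,3-dioxin-4-one is deprotonated with LiN(SiMe3)2 and C-acylated with acetyl chloride to give 2,2-dimethyl-6-(2-oxopropyl)-4H-1,3-dioxin-4-one F5.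
- The dianion of F5 (LiN(i-Pr)2, 2 equiv, THF, −78 °C) is acylated by F4. The stable tetrahedral chelate of F4 blocks proton exchange, and the product is 6-(2,4-dioxohenicosyl)-2,2-dimethyl-4H-1,3-dioxin-4-one F6.
- Heating F6 with MeOH in toluene at 110 °C expels acetone by retro-hetero-Diels–Alder reaction. Methanol traps the acylketene to give 5.

(c) Step 7. Acetate addition may be sluggish on the donor-substituted quinone, may go to the wrong ring carbon, or may be accompanied by acid-induced loss of the O-methyl group.

The fallback brings in the C2 oxygen by nucleophilic epoxidation. It sets out from 11 and returns directly at 14.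
- Weitz–Scheffer epoxidation (H2O2, Na2CO3, aq. THF, 0 °C) should attack the more electrophilic alkyl-substituted C2=C3 double bond. This gives racemic 1-heptadecyl-3-methoxy-7-oxabicyclo[4.1.0]hept-3-ene-2,5-dione F7.
- Brief treatment with cold conc. H2SO4, then pouring onto ice, opens the epoxide at the tertiary carbon. Loss of the C2 proton isomerises it to the hydroxyquinone 14, as is known for 2-alkylquinone oxides.

**Further compounds**
F1 | step 3 | octadecanal | CCCCCCCCCCCCCCCCCC=O
F2 | step 3 | (E)-henicos-3-en-2-one | CCCCCCCCCCCCCCCCC/C=C/C(C)=O
F3 | step 3 | methyl 6-heptadecyl-2-hydroxy-4-oxocyclohex-2-ene-1-carboxylate (racemic, stereocentres lost on aromatisation) | CCCCCCCCCCCCCCCCCC1CC(=O)C=C(O)C1C(=O)OC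
F4 | step 2 | N-methoxy-N-methyloctadecanamide | CCCCCCCCCCCCCCCCCC(=O)N(C)OC
F5 | step 2 | 2,2-dimethyl-6-(2-oxopropyl)-4H-1,3-dioxin-4-one | CC(=O)CC1=CC(=O)OC(C)(C)O1
F6 | step 2 | 6-(2,4-dioxohenicosyl)-2,2-dimethyl-4H-1,3-dioxin-4-one | CCCCCCCCCCCCCCCCCC(=O)CC(=O)CC1=CC(=O)OC(C)(C)O1
F7 | step 7 | 1-heptadecyl-3-methoxy-7-oxabicyclo[4.1.0]hept-3-ene-2,5-dione (racemic) | CCCCCCCCCCCCCCCCCC12OC1C(=O)C=C(OC)C2=O
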